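I decided to read this flask against its two earlier runs by one yardstick instead of the clock.

| setting | north | east | flask |
|---|---|---|---|
| substrate | 0.050 M | 0.050 M | 0.050 M |
| partner | 0.065 M | 0.065 M | 0.0650 M |
| free catalyst | 12 µM | 19 µM | 25 µM |
| second catalyst | 5 mM | 5 mM | 5.0 mM |
| remark | run made earlier | run made earlier |  |
| time |  |  | 10 d |

| run | time / d | target / % | isomer of the product / % | substrate / % |
|---|---|---|---|---|
| north | 1.67 | 61.7 | 6.0 | 0.7 |
| north | 3.00 | 72.0 | 9.8 | 1.0 |
| north | 5.00 | 76.1 | 14.4 | 0 |
| north | 6.00 | 77.2 | 17.7 | 0.8 |
| north | 8.00 | 75.3 | 18.6 | 1.7 |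
| north | 10.0 | 77.0 | 19.6 | 0.4 |
| east | 0.625 | 39.3 | 0.8 | 0.5 |
| east | 2.08 | 64.5 | 7.3 | 0 |
| east | 4.00 | 71.3 | 14.2 | 0.5 |
| east | 5.00 | 73.8 | 18.9 | 0.6 |
| east | 8.00 | 74.5 | 21.7 | 0 |
| east | 10.0 | 75.3 | 21.5 | 1.9 |

(readings scatter by 1 percentage point)

* share of target in target plus isomer of the product at 2.0 h
* share of target in target plus isomer of the product at 10 d

Free catalyst was the setting the runs had turned. By hand I took the turning of target into isomer of the product as pseudo-first-order in target, with a rate proportional to free catalyst and free catalyst unchanged. So I kept one number: the free catalyst of a flask times its time, divided by the free catalyst of the north run. For this flask at 10 d it is 20.8 d, and I call it the north-equivalent time. The runs test it: the east run at 5.00 d stands at 7.92 d, beside the north run at 8.00 d, and their shares of target in target plus isomer read 79.6% and 80.2%.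

Time was the next setting. The east share read 77.4% at 8.00 d and 77.8% at 10.0 d. That last reading stands at 15.8 d, less than this flask reaches, so I reckoned 77.8% for the late share. At 2.0 h the yardstick gives 0.174 d, less than the 0.990 d of the first east reading, where the share read 98.0%, so I expected a higher early share. Partner and second catalyst stood as in both runs, so the readings showed nothing of them and I held them.

The forecast gave 99% and 77%, and said of the isomer: “It therefore forms mainly from the target, not in parallel with it.” Its late share lies 0.80 percentage points below mine.

The flask gave 99.5% at 2.0 h and 77.8% at 10 d, and a tenfold time made no difference. A share in this flask at 10 d, a north-equivalent time of 20.8 d, lying outside the margin of the question would have made the forecast wrong.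

    partner + second catalyst + intermediate → second catalyst + target (k = 136 M⁻² h⁻¹)
    substrate + free catalyst → free catalyst + intermediate (k = 39400 M⁻¹ h⁻¹)
    target + free catalyst ⇌ isomer of the product + free catalyst, rate k3*[free catalyst]*[target] forward; the back reaction follows from the equilibrium constant (K = 0.290, k = 288 M⁻¹ h⁻¹)

A second flask, with 6.20 µM of free catalyst and the other charges and the time unchanged, has a north-equivalent time of 5.17 d, beside the north run at 5.00 d, which read 84.1%. The computed share in that flask at 10 d is 82.5%.

The earlier runs and the new flask stem from a simulated flask for substances that don't exist; noise was put on by code.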